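**Strategy.** The eudesmane core is disconnected across C5–C10 and C3–C4 by a type 1 intramolecular Diels–Alder reaction of an (E,E)-trienal, in which a formyl group on C4 serves as a latent C–O bond. In one operation the cycloaddition closes rings A and B and sets C4, C5 and C10. It exploits the cis-1,3 relationship of the two axial methyl groups on C4 and C10 of ring A, together with the trans ring fusion at C5, both of which follow directly from enal and diene geometry. The precursor is (2E,5R,8E)-2,8-dimethyl-5-(2-silyloxypropan-2-yl)undeca-2,8,10-trienal, made from (R)-α-terpineol. Baeyer–Villiger oxidation later converts the formyl group into the C4 oxygen with retention, and the biaryl is then built on that oxygen.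

Key step: step 7

Remark: the descriptors 4R,5R,7R,10R of the terpenoid part correspond to 4α-aryloxy, 4β-methyl, 5α-H, 7β-side chain and 10β-methyl, so the trienal must be 5R, which (R)-α-terpineol supplies; the bromophenol used in step 12 is assumed to be a catalogue compound.

Step 1
Reactants: 1 (R)-α-terpineol
Product: 2 tert-butyl-dimethyl-{2-[(1R)-4-methylcyclohex-3-en-1-yl]propan-2-yloxy}silane
Conditions: TBSOTf (1.3 equiv), 2,6-lutidine (2 equiv), CH2Cl2, 0 °C → rt
Reagents that add atoms: tert-butyldimethylsilyl trifluoromethanesulfonate, CC(C)(C)[Si](C)(C)OS(=O)(=O)C(F)(F)F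
Why: Silyl triflate with a hindered pyridine base silylates tertiary alcohols reliably (O-silylation); the tert-butyldimethylsilyl group is chosen because it has to outlast the catalytic sulfonic acid of step 2 and the aluminium Lewis acid of step 7, and the stereocentre is not involved.

Step 2
Reactants: 2 tert-butyldimethylsilyl ether of (R)-α-terpineol
Product: 5 (5R)-7,7-dimethoxy-5-[2-(tert-butyldimethylsilyloxy)propan-2-yl]heptan-2-one, via hydroperoxy aldehyde 3 (not isolated), via hydroperoxy acetal 4 (not isolated)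
Conditions: O3, CH2Cl2/MeOH (5:1), −78 °C; TsOH·H2O (10 mol %), rt; NaHCO3, then Me2S, rt
Reagents that add atoms: ozone, [O-][O+]=O; methanol, CO
Why: Ozonolysis in methanol, in which the primary ozonide of the trisubstituted alkene fragments so that the carbonyl oxide sits on the methyl-bearing carbon and is trapped as a methoxy hydroperoxide while the free aldehyde is acetalised by the acid, so that sulfide reduction releases only the ketone and the two termini emerge differentiated in one flask.

Step 3
Reactants: 5 (5R)-keto acetal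
Product: 9 (3R)-1,1-dimethoxy-3-[2-(tert-butyldimethylsilyloxy)propan-2-yl]hept-6-yne, via lithium enolate 6 (not isolated), via enol phosphate 7 (not isolated), via lithium acetylide 8 (not isolated)
Conditions: LDA (1.05 equiv), THF, −78 °C; ClP(O)(OEt)2 (1.1 equiv), −78 °C → rt; LDA (2.3 equiv), −78 °C → rt; aq. NH4Cl
Reagents that add atoms: none
Why: Methyl ketone to terminal alkyne by the enol phosphate route (kinetic deprotonation on the methyl side, O-phosphorylation, double amide-base elimination), which leaves the acetal, the silyl ether and the remote stereocentre untouched.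

Step 4
Reactants: 9 (3R)-alkyne acetal; 10 trimethylaluminium; 11 vinyl bromide
Product: 13 (3E,7R)-9,9-dimethoxy-4-methyl-7-[2-(tert-butyldimethylsilyloxy)propan-2-yl]nona-1,3-diene, via alkenylalane 12 (not isolated)
Conditions: Me3Al (2.5 equiv), Cp2ZrCl2 (0.25 equiv), CH2Cl2, 0 °C → rt; then vinyl bromide (3 equiv, 1 M in THF), Pd(PPh3)4 (5 mol %), ZnCl2 (cat.), THF, rt
Reagents that add atoms: trimethylaluminium, C[Al](C)C; vinyl bromide, C=CBr
Why: Zirconium-catalysed carboalumination adds methyl and aluminium syn across the terminal alkyne with methyl on the internal carbon, and the alkenyl–alkenyl coupling catalysed by zerovalent palladium (Negishi type, zinc-assisted transmetalation) proceeds with retention, so the diene forms as the (E)-isomer with the tether trans and the methyl cis to the vinyl group.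

Step 5
Reactants: 13 (3E,7R)-diene acetal
Product: 14 (3R,6E)-6-methyl-3-[2-(tert-butyldimethylsilyloxy)propan-2-yl]nona-6,8-dienal
Conditions: PPTS (10 mol %), acetone/H2O (10:1), 50 °C
Reagents that add atoms: water, O
Why: Acid-catalysed acetal hydrolysis in wet acetone, where pyridinium tosylate is too weak an acid to protonate the diene or to cleave the tertiary silyl ether.

Step 6
Reactants: 14 (3R,6E)-dienal; 15 2-(triphenylphosphoranylidene)propanal
Product: 16 (2E,5R,8E)-2,8-dimethyl-5-[2-(tert-butyldimethylsilyloxy)propan-2-yl]undeca-2,8,10-trienal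
Conditions: 15 (1.3 equiv), toluene, 90 °C
Reagents that add atoms: 2-(triphenylphosphoranylidene)propanal, CC(C=O)=P(c1ccccc1)(c1ccccc1)c1ccccc1
Why: Wittig olefination with a formyl-stabilised ylide, which reacts only with the aldehyde and gives the (E)-2-methyl enal (formyl trans to the chain) through a reversible, thermodynamically controlled oxaphosphetane, at a temperature well below that of an uncatalysed cycloaddition.

Step 7
Reactants: 16 (2E,5R,8E)-trienal
Product: 17 (1R,4aS,7R,8aR)-1,4a-dimethyl-7-[2-(tert-butyldimethylsilyloxy)propan-2-yl]-1,2,4a,5,6,7,8,8a-octahydronaphthalene-1-carbaldehyde (eudesmane numbering: 4α-CHO, 4β-CH3, 5α-H, 10β-CH3, C1=C2)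
Conditions: Me2AlCl (1.5 equiv, 1 M in hexanes), CH2Cl2, −78 → −20 °C; 1 M HCl, 0 °C
Reagents that add atoms: none
Why: Dimethylaluminium chloride binds the formyl oxygen and lowers the enal LUMO, and the tethered diene then adds in a concerted but asynchronous [4+2] cycloaddition in which the C5–C10 bond runs ahead of the C3–C4 bond. The closest known reaction type is the alkylaluminium-chloride-promoted type 1 intramolecular Diels–Alder reaction of 2,8,10-undecatrienals to trans-fused octalin carbaldehydes. Ring A closes as the new cyclohexene through both new bonds, and ring B closes through the C5–C10 bond with the four-carbon tether C6–C9 folded as a chair. C4 is set by suprafacial addition to the (E)-enal (methyl cis to C6 and therefore β, formyl α), C10 by the (E)-diene geometry (tether outside, methyl inside, hence methyl β and anti to H-5), and C5 by the formyl-endo approach that places C6 exo and gives the trans fusion; the absolute sense of all three follows from C7, whose bulky silyloxypropyl group sits equatorial on the chair tether. The step needs endo over exo addition, one diene face and intact alkene geometry: aluminium coordination reinforces the endo preference, the C7 substituent selects the face, and the aprotic Lewis acid, which destroys adventitious acid as methane, keeps both alkenes from isomerising.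

Step 8
Reactants: 17 octalin aldehyde
Product: 18 (1R,4aR,7R,8aR)-1,4a-dimethyl-7-[2-(tert-butyldimethylsilyloxy)propan-2-yl]decahydronaphthalene-1-carbaldehyde
Conditions: H2 (1 atm), Pd/C (10 %), EtOAc, rt
Reagents that add atoms: none
Why: Heterogeneous hydrogenation of the cis-disubstituted C1=C2 alkene, in which the neopentyl-type aldehyde and the silyl ether are inert in ethyl acetate and no stereocentre is created or touched.

Step 9
Reactants: 18 decalin aldehyde
Product: 20 (1R,4aR,7R,8aR)-1,4a-dimethyl-7-[2-(tert-butyldimethylsilyloxy)propan-2-yl]decahydronaphthalen-1-ol (4α-OH, 4β-CH3), via formate ester 19 (not isolated)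
Conditions: mCPBA (1.5 equiv), CH2Cl2, 0 °C → rt; aq. Na2S2O3/NaHCO3 wash; then K2CO3 (cat.), MeOH, rt
Reagents that add atoms: 3-chloroperoxybenzoic acid, OOC(=O)c1cccc(Cl)c1
Why: Baeyer–Villiger oxidation of an α-quaternary aldehyde, in which the tertiary C4 migrates in preference to hydride and with retention, followed by carbonate-catalysed methanolysis of the formate, so the oxygen ends up 4α (equatorial) with the 4β-methyl still syn to the C10 methyl.

Step 10
Reactants: 21 2-bromo-4-chloro-1-iodobenzene; 22 1,3,5-trimethoxybenzene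
Product: 24 (2-bromo-4-chlorophenyl)(2,4,6-trimethoxyphenyl)iodonium 4-methylbenzenesulfonate, via aryliodine hydroxy tosylate 23 (not isolated)
Conditions: mCPBA (1.1 equiv), TsOH·H2O (1.05 equiv), MeCN, 55 °C; then 22 (1.05 equiv), rt; Et2O trituration
Reagents that add atoms: 1,3,5-trimethoxybenzene, COc1cc(OC)cc(OC)c1; 4-methylbenzenesulfonic acid, Cc1ccc(cc1)S(=O)(=O)O
Why: One-pot iodonium salt synthesis, in which peracid oxidation of the aryl iodide in the presence of sulfonic acid gives the trivalent iodine tosylate that then undergoes electrophilic aromatic substitution on the electron-rich arene.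

Step 11
Reactants: 20 tertiary alcohol; 24 iodonium tosylate
Product: 26 (4R,5R,7R,10R)-4-(2-bromo-4-chlorophenoxy)-11-(tert-butyldimethylsilyloxy)eudesmane (4α-aryloxy, 4β-CH3, 5α-H, 10β-CH3), via sodium alkoxide 25 (not isolated)
Conditions: NaH (1.5 equiv), toluene, 60 °C; then 24 (1.3 equiv), rt → 40 °C
Reagents that add atoms: (2-bromo-4-chlorophenyl)(2,4,6-trimethoxyphenyl)iodonium 4-methylbenzenesulfonate, COc1cc(OC)c([I+]c2ccc(Cl)cc2Br)c(OC)c1.Cc1ccc(cc1)S(=O)(=O)[O-]
Why: Metal-free O-arylation of a tertiary alkoxide with a diaryliodonium salt (ligand exchange at iodine, then ligand coupling), in which the electron-poor, ortho-substituted 2-bromo-4-chlorophenyl group is transferred in preference to the electron-rich trimethoxyphenyl group, and the C4–O bond is never broken, so the configuration is kept.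

Step 12
Reactants: 27 2-allyl-4-bromophenol; 28 bis(pinacolato)diboron
Product: 29 2-allyl-4-(4,4,5,5-tetramethyl-1,3,2-dioxaborolan-2-yl)phenol
Conditions: B2pin2 (1.2 equiv), Pd(dppf)Cl2 (3 mol %), KOAc (3 equiv), 1,4-dioxane, 85 °C
Reagents that add atoms: bis(pinacolato)diboron, CC1(C)OB(OC1(C)C)B1OC(C)(C)C(C)(C)O1
Why: Miyaura borylation of an aryl bromide, which tolerates the free phenol and the allyl group under the weak acetate base.

Step 13
Reactants: 26 bromo chloro aryl ether; 29 phenol boronate
Product: 30 (4R,5R,7R,10R)-4-{[3'-allyl-5-chloro-4'-hydroxy-(1,1'-biphenyl)-2-yl]oxy}-11-(tert-butyldimethylsilyloxy)eudesmane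
Conditions: 29 (1.5 equiv), Pd(dppf)Cl2 (5 mol %), K2CO3 (3 equiv), 1,4-dioxane/H2O (5:1), 85 °C
Reagents that add atoms: 2-allyl-4-(4,4,5,5-tetramethyl-1,3,2-dioxaborolan-2-yl)phenol, C=CCc1cc(B2OC(C)(C)C(C)(C)O2)ccc1O
Why: Suzuki–Miyaura coupling in which oxidative addition to the C–Br bond is much faster than to the C–Cl bond with a bisphosphine palladium catalyst, so only the position ortho to the ether oxygen is arylated.

Step 14
Reactants: 30 biaryl chloride; 31 2-allyl-4,4,5,5-tetramethyl-1,3,2-dioxaborolane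
Product: 32 (4R,5R,7R,10R)-4-{[3',5-diallyl-4'-hydroxy-(1,1'-biphenyl)-2-yl]oxy}-11-(tert-butyldimethylsilyloxy)eudesmane
Conditions: 31 (2 equiv), Pd(OAc)2 (3 mol %), XPhos (6 mol %), K3PO4 (3 equiv), THF/H2O (10:1), 65 °C
Reagents that add atoms: 2-allyl-4,4,5,5-tetramethyl-1,3,2-dioxaborolane, C=CCB1OC(C)(C)C(C)(C)O1
Why: Suzuki–Miyaura allylation of an aryl chloride, for which a bulky electron-rich biarylphosphine enables oxidative addition to the electron-rich C–Cl bond, the unsubstituted allyl boronate can give only one constitutional isomer, and the moderate temperature limits migration of the allyl double bonds.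

Step 15
Reactants: 32 silyl-protected target
Product: 33 target, 2-[(2R,4aR,8R,8aR)-8-{[3',5-diallyl-4'-hydroxy-(1,1'-biphenyl)-2-yl]oxy}-4a,8-dimethyldecahydronaphthalen-2-yl]propan-2-ol
Conditions: Bu4NF (5 equiv), THF, 60 °C
Reagents that add atoms: none
Why: Fluoride-induced desilylation of the tertiary silyl ether under basic conditions, which spares the acid-labile tertiary alkyl aryl ether, the phenol and both allyl groups and touches no stereocentre.

**Compound list**

1 | (R)-α-terpineol | CC1=CC[C@H](C(C)(C)O)CC1 | starting material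
2 | tert-butyl-dimethyl-{2-[(1R)-4-methylcyclohex-3-en-1-yl]propan-2-yloxy}silane | CC1=CC[C@H](C(C)(C)O[Si](C)(C)C(C)(C)C)CC1 | intermediate
3 | (3R)-6-hydroperoxy-6-methoxy-3-[2-(tert-butyldimethylsilyloxy)propan-2-yl]heptanal (both C6 epimers; not isolated) | O=CC[C@H](C(C)(C)O[Si](C)(C)C(C)(C)C)CCC(C)(OC)OO | intermediate
4 | (5R)-2-hydroperoxy-2,7,7-trimethoxy-5-[2-(tert-butyldimethylsilyloxy)propan-2-yl]heptane (both C2 epimers; not isolated) | COC(OC)C[C@H](C(C)(C)O[Si](C)(C)C(C)(C)C)CCC(C)(OC)OO | intermediate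
5 | (5R)-7,7-dimethoxy-5-[2-(tert-butyldimethylsilyloxy)propan-2-yl]heptan-2-one | CC(=O)CC[C@@H](C(C)(C)O[Si](C)(C)C(C)(C)C)CC(OC)OC | intermediate
6 | lithium (5R)-7,7-dimethoxy-5-[2-(tert-butyldimethylsilyloxy)propan-2-yl]hept-1-en-2-olate (not isolated) | [Li+].[O-]C(=C)CC[C@@H](C(C)(C)O[Si](C)(C)C(C)(C)C)CC(OC)OC | intermediate
7 | diethyl (5R)-7,7-dimethoxy-5-[2-(tert-butyldimethylsilyloxy)propan-2-yl]hept-1-en-2-yl phosphate (not isolated) | C=C(OP(=O)(OCC)OCC)CC[C@@H](C(C)(C)O[Si](C)(C)C(C)(C)C)CC(OC)OC | intermediate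
8 | lithium acetylide of 9 (not isolated) | [Li+].[C-]#CCC[C@@H](C(C)(C)O[Si](C)(C)C(C)(C)C)CC(OC)OC | intermediate
9 | (3R)-1,1-dimethoxy-3-[2-(tert-butyldimethylsilyloxy)propan-2-yl]hept-6-yne | C#CCC[C@@H](C(C)(C)O[Si](C)(C)C(C)(C)C)CC(OC)OC | intermediate
10 | trimethylaluminium | C[Al](C)C | starting material
11 | vinyl bromide | C=CBr | starting material
12 | dimethyl{(1E,5R)-7,7-dimethoxy-2-methyl-5-[2-(tert-butyldimethylsilyloxy)propan-2-yl]hept-1-en-1-yl}alane (not isolated) | C[Al](C)/C=C(\C)CC[C@@H](C(C)(C)O[Si](C)(C)C(C)(C)C)CC(OC)OC | intermediate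
13 | (3E,7R)-9,9-dimethoxy-4-methyl-7-[2-(tert-butyldimethylsilyloxy)propan-2-yl]nona-1,3-diene | C=C/C=C(\C)CC[C@@H](C(C)(C)O[Si](C)(C)C(C)(C)C)CC(OC)OC | intermediate
14 | (3R,6E)-6-methyl-3-[2-(tert-butyldimethylsilyloxy)propan-2-yl]nona-6,8-dienal | O=CC[C@H](C(C)(C)O[Si](C)(C)C(C)(C)C)CC/C(C)=C/C=C | intermediate
15 | 2-(triphenylphosphoranylidene)propanal | CC(C=O)=P(c1ccccc1)(c1ccccc1)c1ccccc1 | starting material
16 | (2E,5R,8E)-2,8-dimethyl-5-[2-(tert-butyldimethylsilyloxy)propan-2-yl]undeca-2,8,10-trienal | O=C/C(C)=C/C[C@H](C(C)(C)O[Si](C)(C)C(C)(C)C)CC/C(C)=C/C=C | intermediate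
17 | (1R,4aS,7R,8aR)-1,4a-dimethyl-7-[2-(tert-butyldimethylsilyloxy)propan-2-yl]-1,2,4a,5,6,7,8,8a-octahydronaphthalene-1-carbaldehyde | O=C[C@]1(C)CC=C[C@]2(C)CC[C@@H](C(C)(C)O[Si](C)(C)C(C)(C)C)C[C@H]21 | intermediate
18 | (1R,4aR,7R,8aR)-1,4a-dimethyl-7-[2-(tert-butyldimethylsilyloxy)propan-2-yl]decahydronaphthalene-1-carbaldehyde | O=C[C@]1(C)CCC[C@]2(C)CC[C@@H](C(C)(C)O[Si](C)(C)C(C)(C)C)C[C@H]21 | intermediate
19 | (1R,4aR,7R,8aR)-1,4a-dimethyl-7-[2-(tert-butyldimethylsilyloxy)propan-2-yl]decahydronaphthalen-1-yl formate (not isolated) | O=CO[C@]1(C)CCC[C@]2(C)CC[C@@H](C(C)(C)O[Si](C)(C)C(C)(C)C)C[C@H]21 | intermediate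
20 | (1R,4aR,7R,8aR)-1,4a-dimethyl-7-[2-(tert-butyldimethylsilyloxy)propan-2-yl]decahydronaphthalen-1-ol | O[C@]1(C)CCC[C@]2(C)CC[C@@H](C(C)(C)O[Si](C)(C)C(C)(C)C)C[C@H]21 | intermediate
21 | 2-bromo-4-chloro-1-iodobenzene | Clc1ccc(I)c(Br)c1 | starting material
22 | 1,3,5-trimethoxybenzene | COc1cc(OC)cc(OC)c1 | starting material
23 | 2-bromo-4-chloro-1-[hydroxy(tosyloxy)iodo]benzene (not isolated) | Cc1ccc(cc1)S(=O)(=O)OI(O)c1ccc(Cl)cc1Br | intermediate
24 | (2-bromo-4-chlorophenyl)(2,4,6-trimethoxyphenyl)iodonium 4-methylbenzenesulfonate | COc1cc(OC)c([I+]c2ccc(Cl)cc2Br)c(OC)c1.Cc1ccc(cc1)S(=O)(=O)[O-] | intermediate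
25 | sodium alkoxide of 20 (not isolated) | [Na+].[O-][C@]1(C)CCC[C@]2(C)CC[C@@H](C(C)(C)O[Si](C)(C)C(C)(C)C)C[C@H]21 | intermediate
26 | (4R,5R,7R,10R)-4-(2-bromo-4-chlorophenoxy)-11-(tert-butyldimethylsilyloxy)eudesmane | Clc1ccc(O[C@]2(C)CCC[C@]3(C)CC[C@@H](C(C)(C)O[Si](C)(C)C(C)(C)C)C[C@H]32)c(Br)c1 | intermediate
27 | 2-allyl-4-bromophenol | C=CCc1cc(Br)ccc1O | starting material
28 | bis(pinacolato)diboron | CC1(C)OB(OC1(C)C)B1OC(C)(C)C(C)(C)O1 | starting material
29 | 2-allyl-4-(4,4,5,5-tetramethyl-1,3,2-dioxaborolan-2-yl)phenol | C=CCc1cc(B2OC(C)(C)C(C)(C)O2)ccc1O | intermediate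
30 | (4R,5R,7R,10R)-4-{[3'-allyl-5-chloro-4'-hydroxy-(1,1'-biphenyl)-2-yl]oxy}-11-(tert-butyldimethylsilyloxy)eudesmane | Clc1ccc(O[C@]2(C)CCC[C@]3(C)CC[C@@H](C(C)(C)O[Si](C)(C)C(C)(C)C)C[C@H]32)c(-c2ccc(O)c(CC=C)c2)c1 | intermediate
31 | 2-allyl-4,4,5,5-tetramethyl-1,3,2-dioxaborolane | C=CCB1OC(C)(C)C(C)(C)O1 | starting material
32 | (4R,5R,7R,10R)-4-{[3',5-diallyl-4'-hydroxy-(1,1'-biphenyl)-2-yl]oxy}-11-(tert-butyldimethylsilyloxy)eudesmane | C=CCc1ccc(O[C@]2(C)CCC[C@]3(C)CC[C@@H](C(C)(C)O[Si](C)(C)C(C)(C)C)C[C@H]32)c(-c2ccc(O)c(CC=C)c2)c1 | intermediate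
33 | 2-[(2R,4aR,8R,8aR)-8-{[3',5-diallyl-4'-hydroxy-(1,1'-biphenyl)-2-yl]oxy}-4a,8-dimethyldecahydronaphthalen-2-yl]propan-2-ol (CNP0219722.1) | C=CCc1ccc(O[C@]2(C)CCC[C@]3(C)CC[C@@H](C(C)(C)O)C[C@H]32)c(-c2ccc(O)c(CC=C)c2)c1 | target

**Step count.** Total: 15 steps (13 on the main line and one each for coupling partners 24 and 29). Longest linear sequence: 13 steps (steps 1–9, 11, 13, 14 and 15).

**Steps most likely to fail**

1. Step 7. The diene terminus C10 carries both the tether and an inside methyl group and may react too slowly. Exo addition, cationic oligomerisation of the diene or methyl transfer from aluminium to the aldehyde could then compete, and endo and facial control would erode. Fallback: the neutral carbonyl activation is replaced by a cationic cycloaddition of an acetal. It sets out from trienal 16, which with 1,2-bis(trimethylsilyloxy)ethane and catalytic TMSOTf (CH2Cl2, −78 °C) should give the dioxolane F1. Catalytic TfOH (CH2Cl2, −78 → −40 °C) should open F1 to a 2-alkoxyallyl cation, a far stronger dienophile, which should close through the same chair tether to the cycloadduct acetal F2. Aqueous HCl in THF at rt then hydrolyses F2 and the route is rejoined at aldehyde 17.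

2. Step 11. The hindered tertiary alkoxide may act as a base towards the iodonium salt (ortho deprotonation and aryne formation, giving regioisomeric ethers or none), or ligand coupling at iodine may be too slow. Fallback: nucleophilic aromatic substitution replaces the iodine-mediated coupling. It sets out from alcohol 20, which with KHMDS (THF, 0 °C) and 2-bromo-1-fluoro-4-nitrobenzene should give the nitroaryl ether F3. Fe and NH4Cl (EtOH/H2O, 70 °C) should reduce F3 to the aniline F4. tert-Butyl nitrite and CuCl2 in MeCN at 60 °C (non-aqueous Sandmeyer chlorination through the diazonium chloride F5) then install chlorine and return to aryl ether 26.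

3. Step 4. The Lewis-acidic alane medium may ionise the dimethyl acetal (methyl transfer to the oxocarbenium ion) during carbometalation, and the trisubstituted alkenylalane may couple sluggishly. Fallback: aluminium is replaced by boron under conditions that are not Lewis acidic. It sets out from alkyne 9, where copper-catalysed borylmethylation (CuCl, Xantphos, B2pin2, NaOt-Bu, MeI, THF, rt; syn addition of boron and methyl) should give the (E)-alkenylboronate F6. Suzuki–Miyaura coupling of F6 with vinyl bromide 11 (Pd(dppf)Cl2, K3PO4, THF/H2O, 50 °C, sealed vessel) returns to diene acetal 13.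

**Further compounds**

F1 | step 7 | 2-{(2E,5R,8E)-8-methyl-5-[2-(tert-butyldimethylsilyloxy)propan-2-yl]undeca-2,8,10-trien-2-yl}-1,3-dioxolane | C1COC(O1)/C(C)=C/C[C@H](C(C)(C)O[Si](C)(C)C(C)(C)C)CC/C(C)=C/C=C
F2 | step 7 | 2-{(1R,4aS,7R,8aR)-1,4a-dimethyl-7-[2-(tert-butyldimethylsilyloxy)propan-2-yl]-1,2,4a,5,6,7,8,8a-octahydronaphthalen-1-yl}-1,3-dioxolane | O1CCOC1[C@]1(C)CC=C[C@]2(C)CC[C@@H](C(C)(C)O[Si](C)(C)C(C)(C)C)C[C@H]21
F3 | step 11 | (4R,5R,7R,10R)-4-(2-bromo-4-nitrophenoxy)-11-(tert-butyldimethylsilyloxy)eudesmane | [O-][N+](=O)c1ccc(O[C@]2(C)CCC[C@]3(C)CC[C@@H](C(C)(C)O[Si](C)(C)C(C)(C)C)C[C@H]32)c(Br)c1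
F4 | step 11 | (4R,5R,7R,10R)-4-(4-amino-2-bromophenoxy)-11-(tert-butyldimethylsilyloxy)eudesmane | Nc1ccc(O[C@]2(C)CCC[C@]3(C)CC[C@@H](C(C)(C)O[Si](C)(C)C(C)(C)C)C[C@H]32)c(Br)c1
F5 | step 11 | 3-bromo-4-{[(4R,5R,7R,10R)-11-(tert-butyldimethylsilyloxy)eudesman-4-yl]oxy}benzenediazonium chloride | N#[N+]c1ccc(O[C@]2(C)CCC[C@]3(C)CC[C@@H](C(C)(C)O[Si](C)(C)C(C)(C)C)C[C@H]32)c(Br)c1.[Cl-]
F6 | step 4 | 2-{(1E,5R)-7,7-dimethoxy-2-methyl-5-[2-(tert-butyldimethylsilyloxy)propan-2-yl]hept-1-en-1-yl}-4,4,5,5-tetramethyl-1,3,2-dioxaborolane | CC1(C)OB(OC1(C)C)/C=C(\C)CC[C@@H](C(C)(C)O[Si](C)(C)C(C)(C)C)CC(OC)OC
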